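**Strategy**

The C6–CH2 bond is formed by a Stille allyl–aryl coupling at the chromone stage. Ring A is a phloroglucinol whose C6 is the only carbon ortho to the C5 hydroxyl that is hydrogen-bonded to the C4 carbonyl; because O1 of the flat γ-pyranone ring is tied up as a vinylogous ester, electrophilic iodination goes to C6 and not C8. The precursor of the key step is therefore 5-hydroxy-6-iodo-7-(methoxymethoxy)chromone, and (E)-geranyltributylstannane delivers the intact C10 chain to C6 in one neutral operation with the 2E alkene preserved. The C2 stereocentre is set afterwards by rhodium-catalysed asymmetric 1,4-addition of the 3,4-dimethoxyphenyl group to the geranylated chromone.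

Key step: step 4

Assumption: (S,S)-Ph-bod* is taken as the ligand enantiomer that delivers the aryl group to the face of C2 giving the 2S flavanone, by analogy with the sense of induction for cyclic enones; should the sense be opposite, the (R,R)-ligand is used.

**Route**

Step 1
Reactants: 1 5,7-dihydroxy-4H-chromen-4-one
Product: 2 5-hydroxy-7-(methoxymethoxy)-4H-chromen-4-one
Conditions: MOMCl (1.1 equiv), K2CO3 (1.5 equiv), acetone, 0 °C to rt
Reagents that add atoms: chloromethyl methyl ether, COCCl
Why: Williamson-type O-alkylation (MOM ether formation) should take place only at the acidic, non-chelated 7-OH, while the 5-OH, held in a hydrogen bond to the C4 carbonyl, stays free as the directing group for step 2.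

Step 2
Reactants: 2 5-hydroxy-7-(methoxymethoxy)-4H-chromen-4-one
Product: 3 5-hydroxy-6-iodo-7-(methoxymethoxy)-4H-chromen-4-one
Conditions: BnMe3N+ ICl2− (1.05 equiv), CaCO3 (1.5 equiv), CH2Cl2/MeOH 5:2, rt, dark
Reagents that add atoms: benzyltrimethylammonium dichloroiodate, C[N+](C)(C)Cc1ccccc1.Cl[I-]Cl
Why: Electrophilic aromatic iodination of a phenol with a dichloroiodate salt should occur ortho to the free chelated 5-OH at C6, since C8 is less activated (O1 is part of the vinylogous ester) and C3 is a deactivated enone α-carbon, while CaCO3 takes up the HCl so that the MOM acetal survives.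

Step 3
Reactants: 4 geranyl chloride, (2E)-1-chloro-3,7-dimethylocta-2,6-diene
Product: 5 tributyl[(2E)-3,7-dimethylocta-2,6-dien-1-yl]stannane
Conditions: Bu3SnH, LDA, THF, 0 °C; then 4, −78 °C to 0 °C
Reagents that add atoms: tributyltin hydride, CCCC[SnH](CCCC)CCCC
Why: SN2 displacement of the primary allylic chloride by the tributylstannyl anion should occur at C1 without allylic transposition and with the 2E geometry kept.

Step 4
Reactants: 3 5-hydroxy-6-iodo-7-(methoxymethoxy)-4H-chromen-4-one; 5 tributyl[(2E)-3,7-dimethylocta-2,6-dien-1-yl]stannane (1.5 equiv)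
Product: 6 6-[(2E)-3,7-dimethylocta-2,6-dien-1-yl]-5-hydroxy-7-(methoxymethoxy)-4H-chromen-4-one
Conditions: Pd(PPh3)4 (10 mol%), DMF (degassed), 80 °C; aq KF work-up
Reagents that add atoms: none
Why: Migita–Kosugi–Stille allylation: Pd(0) inserts into the C6–I bond of 3, the geranyl group passes from tin to palladium, and reductive elimination from the aryl(η3-geranyl)palladium species forms the C6–CH2 bond. The closest known reaction type is the Stille coupling of aryl iodides with prenyl- and geranyl-tributylstannanes. No ring is closed and no stereocentre is formed; the only stereochemical element is the 2E alkene, which should be retained because syn/anti exchange in the η3-allyl requires a tertiary σ-allylpalladium species that should form more slowly than reductive elimination. The step needs site selectivity on ring A, linear over branched attachment and E retention: the site is fixed by the iodine at C6, and the linear product follows from C–C bond formation at the unsubstituted CH2 terminus of the allyl ligand, favoured further by the two ortho substituents (5-OH, 7-OMOM) on the aryl partner. Neutral conditions should leave the base-sensitive γ-pyranone ring, the MOM acetal and the free phenol untouched.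

Step 5
Reactants: 6 6-[(2E)-3,7-dimethylocta-2,6-dien-1-yl]-5-hydroxy-7-(methoxymethoxy)-4H-chromen-4-one; 7 (3,4-dimethoxyphenyl)boronic acid (3 equiv)
Product: 8 (2S)-2-(3,4-dimethoxyphenyl)-6-[(2E)-3,7-dimethylocta-2,6-dien-1-yl]-5-hydroxy-7-(methoxymethoxy)-2,3-dihydro-4H-chromen-4-one
Conditions: [RhCl(C2H4)2]2 (2.5 mol%), (S,S)-Ph-bod* [(1S,4S)-2,5-diphenylbicyclo[2.2.2]octa-2,5-diene] (5.5 mol%), aq KOH (10 mol%), 1,4-dioxane/H2O 10:1, 40 °C
Reagents that add atoms: none
Why: Hayashi–Miyaura rhodium-catalysed asymmetric 1,4-addition of an arylboronic acid to a chromone: the aryl–rhodium species adds across C2=C3 with the aryl group delivered to C2 on the face selected by the C2-symmetric chiral diene (catalyst control), and protonolysis of the rhodium enolate should give the 2S flavanone, the isolated trisubstituted alkenes being inert.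

Step 6
Reactants: 8 (2S)-2-(3,4-dimethoxyphenyl)-6-[(2E)-3,7-dimethylocta-2,6-dien-1-yl]-5-hydroxy-7-(methoxymethoxy)-2,3-dihydro-4H-chromen-4-one
Product: 9 (2S)-2-(3,4-dimethoxyphenyl)-6-[(2E)-3,7-dimethylocta-2,6-dien-1-yl]-5,7-dihydroxy-2,3-dihydro-4H-chromen-4-one
Conditions: 2 M aq HCl/MeOH 1:5, 45 °C
Reagents that add atoms: none
Why: Acid-catalysed methanolysis of the phenolic MOM acetal should free the 7-OH, the dilute acid and moderate temperature being chosen so that the geranyl alkenes are not protonated (no chroman formation with the flanking hydroxyls) and the C2 stereocentre, which epimerises through base-mediated ring opening, is not touched.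

**Compound list**

1 | 5,7-dihydroxy-4H-chromen-4-one | O=c1ccoc2cc(O)cc(O)c12 | starting material
2 | 5-hydroxy-7-(methoxymethoxy)-4H-chromen-4-one | O=c1ccoc2cc(OCOC)cc(O)c12 | intermediate
3 | 5-hydroxy-6-iodo-7-(methoxymethoxy)-4H-chromen-4-one | O=c1ccoc2cc(OCOC)c(I)c(O)c12 | intermediate
4 | geranyl chloride, (2E)-1-chloro-3,7-dimethylocta-2,6-diene | ClC/C=C(\C)CCC=C(C)C | starting material
5 | tributyl[(2E)-3,7-dimethylocta-2,6-dien-1-yl]stannane | CCCC[Sn](CCCC)(CCCC)C/C=C(\C)CCC=C(C)C | intermediate
6 | 6-[(2E)-3,7-dimethylocta-2,6-dien-1-yl]-5-hydroxy-7-(methoxymethoxy)-4H-chromen-4-one | O=c1ccoc2cc(OCOC)c(C/C=C(\C)CCC=C(C)C)c(O)c12 | intermediate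
7 | (3,4-dimethoxyphenyl)boronic acid | COc1ccc(B(O)O)cc1OC | starting material
8 | (2S)-2-(3,4-dimethoxyphenyl)-6-[(2E)-3,7-dimethylocta-2,6-dien-1-yl]-5-hydroxy-7-(methoxymethoxy)-2,3-dihydro-4H-chromen-4-one | COc1ccc([C@@H]2CC(=O)c3c(cc(OCOC)c(C/C=C(\C)CCC=C(C)C)c3O)O2)cc1OC | intermediate
9 | (2S)-2-(3,4-dimethoxyphenyl)-6-[(2E)-3,7-dimethylocta-2,6-dien-1-yl]-5,7-dihydroxy-2,3-dihydro-4H-chromen-4-one | COc1ccc([C@@H]2CC(=O)c3c(cc(O)c(C/C=C(\C)CCC=C(C)C)c3O)O2)cc1OC | target

**Step count and risks**

Total step count: 6. Longest linear sequence: 5 (steps 1, 2, 4, 5, 6 from compound 1).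

Steps most likely to fail:

1. Step 4 (key step). The geranyl group may be transferred with allylic transposition, giving the branched attachment, the 2E geometry may erode through η3/η1 interconversion, or transmetalation at the doubly ortho-substituted arylpalladium may be slow enough for protodeiodination to compete. The fallback reverses the polarity of the two partners and sets out from compound 3. Miyaura borylation (B2pin2, PdCl2(dppf), KOAc, dioxane, 85 °C) should give 5-hydroxy-7-(methoxymethoxy)-6-(4,4,5,5-tetramethyl-1,3,2-dioxaborolan-2-yl)-4H-chromen-4-one F1. Suzuki–Miyaura allyl–aryl coupling of this boronate with commercial geranyl bromide (Pd(PPh3)4, CsF, THF, 50 °C) follows; here the η3-geranylpalladium complex is formed from the E-allylic bromide with retention and is arylated at its CH2 terminus. The fallback comes back to the route at compound 6.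

2. Step 5. The free 5-OH may protonate the aryl–rhodium species faster than it adds to the chromone, so that conversion stalls, or the product may lose enantiomeric purity by ring opening and reclosure in the slightly basic medium. The fallback moves the conjugate addition to a phenol-free substrate and sets out from compound 6. Capping of the 5-OH (NaH, MOMCl, DMF, 0 °C) should give 6-[(2E)-3,7-dimethylocta-2,6-dien-1-yl]-5,7-bis(methoxymethoxy)-4H-chromen-4-one F2. The same rhodium/diene 1,4-addition of 7 should then give (2S)-2-(3,4-dimethoxyphenyl)-6-[(2E)-3,7-dimethylocta-2,6-dien-1-yl]-5,7-bis(methoxymethoxy)-2,3-dihydro-4H-chromen-4-one F3. Both acetals are cleaved together with HCl/MeOH, so the fallback comes back to the route at compound 9.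

3. Step 2. Site control in the iodination may be incomplete (attack at C8 or at both C6 and C8), or the acetal may be lost to the HCl released. The fallback bypasses the iodide and sets out from compound 1. Classical nuclear C-alkylation of the chromone phenoxide with geranyl bromide (NaOMe, MeOH, 0 °C to rt) should give 6-[(2E)-3,7-dimethylocta-2,6-dien-1-yl]-5,7-dihydroxy-4H-chromen-4-one F4, which would have to be separated from the C8- and O-alkylated isomers. Selective 7-O-protection as in step 1 (MOMCl, K2CO3, acetone) then comes back to the route at compound 6, and steps 3 and 4 are no longer needed.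

**Further compounds**

F1 | step 4 | 5-hydroxy-7-(methoxymethoxy)-6-(4,4,5,5-tetramethyl-1,3,2-dioxaborolan-2-yl)-4H-chromen-4-one | O=c1ccoc2cc(OCOC)c(B3OC(C)(C)C(C)(C)O3)c(O)c12
F2 | step 5 | 6-[(2E)-3,7-dimethylocta-2,6-dien-1-yl]-5,7-bis(methoxymethoxy)-4H-chromen-4-one | O=c1ccoc2cc(OCOC)c(C/C=C(\C)CCC=C(C)C)c(OCOC)c12
F3 | step 5 | (2S)-2-(3,4-dimethoxyphenyl)-6-[(2E)-3,7-dimethylocta-2,6-dien-1-yl]-5,7-bis(methoxymethoxy)-2,3-dihydro-4H-chromen-4-one | COc1ccc([C@@H]2CC(=O)c3c(cc(OCOC)c(C/C=C(\C)CCC=C(C)C)c3OCOC)O2)cc1OC
F4 | step 2 | 6-[(2E)-3,7-dimethylocta-2,6-dien-1-yl]-5,7-dihydroxy-4H-chromen-4-one | O=c1ccoc2cc(O)c(C/C=C(\C)CCC=C(C)C)c(O)c12
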